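## Analysis of the target

Target 16 is a flavone: a chromen-4-one, in which benzo ring A is fused to pyranone ring C, with a 3,5-dihydroxy-4-methoxyphenyl group (ring B) on C2. It has no stereocentre and no stereogenic double bond, so the problem is one of constitution only. Every position of the bicycle is substituted: C3 carries OMe, C5 a hydroxyl hydrogen-bonded to the C4 carbonyl, and C6, C7 and C8 carry OMe, so ring A is a hexasubstituted benzene with five oxygens (O1 included). Eight oxygen substituents must end as three free phenols (C5, C3', C5') and five methyl ethers, which makes the differentiation of oxygens the main bookkeeping task. The free phenols sit on electron-rich rings and are sensitive to oxidants and to base in air, and the pyranone C2 is open to conjugate attack by hard nucleophiles; the ring B phenols are therefore carried as benzyl ethers and released last. The real difficulty is ring A, because the classical flavone syntheses presuppose a fully oxygenated and differentiated acetophenone or benzaldehyde. The strategy rests on the fact that C5 and C7 are at the oxidation level of carbonyl carbons while C6 and C8 are methoxy-bearing carbons at the level of methoxymethylene groups. The chain C8–C7–C6–C5 thus reads as a methoxylated β-polycarbonyl chain closed onto C8a and C4a of a pyranone that is already in place.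

## Retrosynthetic reasoning

Flavone numbering is used for all intermediates, also before ring A exists.

16 ⇒ 15. The two benzylic C–O bonds on ring B are cut last. The 3',5'-diol next to a methoxy group is the most oxidation-prone part of 16, so it stays masked as dibenzyl ether 15 and is freed by hydrogenolysis. This neutral step leaves the methyl ethers, the chelated 5-OH and the C2=C3 bond alone.

15 ⇒ 14. The O–CH3 bond at C7 is cut next, leading to 5,7-diol 14. Its two hydroxyls differ sharply: the 7-OH is a vinylogous acid para to the C4 carbonyl, the 5-OH is held in a hydrogen bond to that carbonyl. The forward methylation must touch only the 7-OH. The gain is that ring A may be made with two free hydroxyls, which is what a carbonyl-based ring synthesis delivers.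

14 ⇒ 12 + 4 (key disconnection). Cutting C7–C8 and C5–C6 removes C7 and C6 as one molecule of methyl methoxyacetate (4). What remains is pyranone 12, in which C8 is a methoxymethyl group on C8a and C5 is a methyl ester on C4a. These bonds are chosen over the bonds of ring C because this cut creates the ring A oxygens instead of presupposing them in a hexasubstituted benzene. Both fragments are also at the correct oxidation level, so no redox step follows. In the forward direction a lithium amide must deprotonate the methoxymethyl group of 12, the extended enolate must be acylated by 4 (Claisen), and ketone 13 must close through its outer carbon onto the ester (Dieckmann) and aromatise.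

12 ⇒ 8 + 9. The pyranone is opened at O1–C2 and at C4–C4a. Methyl 4-methoxy-3-oxobutanoate (9) supplies C8, C8a, O1, C4a and the ester carbon C5. The 2,3-dimethoxyacrylic acid 8 supplies C4, C3 with its methoxy group, and C2 with ring B and a methoxy leaving group. Forward, the magnesium enolate of 9 is C-acylated by acid chloride 10 to tricarbonyl ester 11, whose enol oxygen displaces the β-methoxy group by addition–elimination. This is an established way to 4-pyranone-3-carboxylates, and it brings in the C3 methoxy group at the start instead of by late oxidation.

8 ⇒ 7 ⇒ 6 ⇒ 3 + 4. Acid 8 comes from methyl ester 7, the enol methyl ether of β-keto ester 6. Cutting the C2–C3 bond of 6 gives benzoic acid 3 (as its chloride 5) and a second molecule of 4. The forward steps are an ester enolate acylation, a methylation that must go through oxygen and not carbon, and a saponification. Ester 4 is thus used twice, once for C3/C4 and once for C6/C7.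

3 ⇒ 1. The benzyl ethers are removed retrosynthetically to reach commercial 3,5-dihydroxy-4-methoxybenzoic acid (1). Forward, all three acidic sites are benzylated to benzyl ester 2, which is saponified in the same pot.

## Alternatives that were turned down

Alternative 1: The C3–C4 bond of ring C is cut by a reductive pinacol coupling. Ring A enters as a hexasubstituted benzaldehyde whose phenol oxygen already carries C2, ring B and a second, aliphatic aldehyde: 2-{1-[3,5-bis(benzyloxy)-4-methoxyphenyl]-2-oxoethoxy}-6-(benzyloxy)-3,4,5-trimethoxybenzaldehyde A2.
- Forward key step: divalent samarium reduces the aromatic aldehyde to a ketyl, which adds to the tethered aldehyde and closes ring C as the flavan-3,4-diol A1. Both carbinols are then oxidised, the 3,4-dione enolises to the flavonol, the 3-OH is methylated and three benzyl ethers (one on O5) are removed.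
- For it: six-ring ketyl–aldehyde couplings are mild and dependable, and the O5 benzyl group makes the C5/C7 distinction trivial. As a single ring-closing event it is more predictable than the key step chosen here.
- Against it: the pentaoxygenated, differentiated ring A is assumed in the starting benzaldehyde, not built. The α-aryloxy aldehyde of A2 invites reductive C–O cleavage and β-elimination under the same electron-transfer conditions. Three stereocentres are made only to be destroyed, and two alcohol oxidations must be run on electron-rich rings.
- Comparison: the chosen route has no redox detour, fewer steps after the key step, and assembles ring A from two-carbon esters at the right oxidation level.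

Alternative 2: Three bonds of ring C are cut at once (C4a–C4, C4–C3, O1–C2). The partners are the symmetric 2-iodo-4,5,6-trimethoxybenzene-1,3-diol A4, the ring B alkyne 1,3-bis(benzyloxy)-5-ethynyl-2-methoxybenzene A5 and one carbonyl carbon from a carbonylating atmosphere.
- Forward key step: a carbonylative Sonogashira-type coupling followed by closure of the phenol onto the ynone gives the 5-hydroxyflavone A3.
- For it: one step gives the whole flavone skeleton. The symmetry of A4 removes the question of which phenol closes, and the other phenol becomes the 5-OH without a protecting group. In convergence it is clearly stronger than the chosen route.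
- Against it: A3 has hydrogen at C3. The 3-methoxy group would need later C3 oxygenation (protection of the 5-OH, metalation or epoxidation, oxidation, methylation), which costs more steps than the annulation saves. A4 is itself a multi-step target, slow in oxidative addition to zerovalent palladium with both ortho positions occupied, and prone to quinone formation. The ynone can also close 5-exo to an aurone.
- Comparison: the chosen route carries the C3 methoxy group from the acrylate stage and makes the ring A oxygens instead of requiring them.

Alternative 3: The bonds C8a–O1, C4a–C4 and O1–C2 are cut. The partners are 3,4,5,6-tetramethoxybenzyne A8, released by fluoride from 2,3,4,5-tetramethoxy-6-(trimethylsilyl)phenyl triflate A7, and acid 8 of the present route.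
- Forward key step: the aryne takes up the carboxyl group of 8 across its strained bond (oxygen on one carbon, acyl on the other), and the phenoxide closes on C2 with loss of the methoxy group. The product is the pentamethoxyflavone A6, which then needs chelation-directed cleavage of the 5-methyl ether and debenzylation.
- For it: the flavone core follows in one step from an intermediate that is made anyway, the aryne is symmetric, and the 3-OMe is in place. In step count after 8 it is shorter than the chosen route.
- Against it: A7 is a hexasubstituted benzene with silyl, triflate and four methoxy groups, so the difficulty of ring A is moved into a multi-step precursor. Acyl transfer to the aryl anion competes with its protonation by the acid, which leads to a dead-end aryl ester, and two flanking methoxy groups hinder the aryne. The end game must cleave one methyl ether out of six.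
- Comparison: the chosen route needs no preformed hexasubstituted benzene, builds ring A from commodity esters, and produces the C5/C7 pair as two hydroxyls that chelation distinguishes in a methylation, not a demethylation.

Key step: step 6

Assumption: 7, 8, 10 and 11 are carried as E/Z mixtures and 6 and 13 as racemates, because these stereo-elements vanish when rings C and A form; 1, 4 and 9 are taken as commercial.

## Route

Step 1
Reactants: 1 3,5-dihydroxy-4-methoxybenzoic acid
Product: 3 3,5-bis(benzyloxy)-4-methoxybenzoic acid, via benzyl ester 2 (not isolated)
Conditions: BnBr (3.5 equiv), K2CO3, DMF, 60 °C; then aq. NaOH, MeOH, 70 °C; aq. HCl to pH 2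
Reagents that add atoms: benzyl bromide, BrCc1ccccc1; sodium hydroxide, [Na+].[OH-]
Why: Williamson O-benzylation of both phenols and of the carboxylate, followed in the same pot by saponification of the benzyl ester through acyl–oxygen cleavage. Aryl benzyl ethers are inert to hot aqueous base, and the acid should precipitate on acidification.

Step 2
Reactants: 3 3,5-bis(benzyloxy)-4-methoxybenzoic acid; 4 methyl methoxyacetate
Product: 6 methyl 3-[3,5-bis(benzyloxy)-4-methoxyphenyl]-2-methoxy-3-oxopropanoate (racemic), via aroyl chloride 5 (not isolated)
Conditions: (COCl)2, cat. DMF, CH2Cl2, 0 °C to rt, evaporate; add in THF to 4 (2.2 equiv)/LiN(SiMe3)2 (2.2 equiv), THF, −78 °C; aq. NH4Cl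
Reagents that add atoms: none
Why: C-acylation of a lithium ester enolate by an acid chloride (crossed Claisen-type acylation). Two equivalents of enolate are used because the β-keto ester is deprotonated as it forms, which also protects it from a second acylation, and inverse addition keeps the enolate in excess.

Step 3
Reactants: 6 methyl 3-[3,5-bis(benzyloxy)-4-methoxyphenyl]-2-methoxy-3-oxopropanoate
Product: 7 methyl 3-[3,5-bis(benzyloxy)-4-methoxyphenyl]-2,3-dimethoxyprop-2-enoate (E/Z mixture)
Conditions: KN(SiMe3)2 (1.1 equiv), THF–DMPU, −78 °C; Me2SO4, −78 to 0 °C
Reagents that add atoms: dimethyl sulfate, COS(=O)(=O)OC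
Why: O-alkylation of a β-keto ester enolate. A dissociated potassium enolate in a dipolar cosolvent meets a hard sulfate electrophile, and the α-carbon is already tertiary and carries a methoxy group, so attack through oxygen should dominate.

Step 4
Reactants: 7 methyl 3-[3,5-bis(benzyloxy)-4-methoxyphenyl]-2,3-dimethoxyprop-2-enoate
Product: 8 3-[3,5-bis(benzyloxy)-4-methoxyphenyl]-2,3-dimethoxyprop-2-enoic acid (E/Z mixture)
Conditions: LiOH, THF/MeOH/H2O, 40 °C; then 1 M HCl to pH 3, 0 °C
Reagents that add atoms: lithium hydroxide, [Li+].[OH-]
Why: Ester saponification. The push–pull enol ether is a vinylogous carbonate whose β-carbon is deactivated towards hydroxide by the aryl and methoxy donors, and it should tolerate a brief cold acidification.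

Step 5
Reactants: 8 3-[3,5-bis(benzyloxy)-4-methoxyphenyl]-2,3-dimethoxyprop-2-enoic acid; 9 methyl 4-methoxy-3-oxobutanoate
Product: 12 methyl 6-[3,5-bis(benzyloxy)-4-methoxyphenyl]-5-methoxy-2-(methoxymethyl)-4-oxo-4H-pyran-3-carboxylate, via acryloyl chloride 10 (not isolated), via acyclic tricarbonyl ester 11 (not isolated)
Conditions: (COCl)2, cat. DMF, CH2Cl2, 0 °C, evaporate; 9, MgCl2, pyridine, CH2Cl2, 0 °C to rt; 1 M HCl wash; crude 11, cat. TsOH, toluene, 70 °C
Reagents that add atoms: none
Why: C-acylation of the chelated magnesium enolate of a β-keto ester by an acid chloride (MgCl2–amine soft enolisation). Acid-catalysed 6-endo-trig oxa-Michael addition of the ketone enol oxygen to the β-methoxy enone and loss of methanol then close the 4-pyranone by addition–elimination. The ketone enol is a better nucleophile than the ester carbonyl, so closure through the methoxyacetyl oxygen is expected.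

Step 6
Reactants: 12 methyl 6-[3,5-bis(benzyloxy)-4-methoxyphenyl]-5-methoxy-2-(methoxymethyl)-4-oxo-4H-pyran-3-carboxylate; 4 methyl methoxyacetate
Product: 14 2-[3,5-bis(benzyloxy)-4-methoxyphenyl]-5,7-dihydroxy-3,6,8-trimethoxychromen-4-one, via Claisen ketone 13 (not isolated)
Conditions: LiN(SiMe3)2 (1.05 equiv), THF, −78 °C; 4 (1.5 equiv), −78 to 0 °C; then LiN(SiMe3)2 (3 equiv), 0 to 40 °C; aq. HCl
Reagents that add atoms: none
Why: The only acidic C–H bonds of 12 are those of the methoxymethyl group, which is vinylogously activated by the C4 carbonyl and by the ester through the C8a=C4a bond, so one equivalent of LiN(SiMe3)2 should give a single extended enolate that also shields the pyranone from nucleophilic ring opening. This anion attacks the inductively activated carbonyl of 4 through its exocyclic carbon (Claisen condensation, bond C8–C7), and the released methoxide deprotonates the doubly activated methine of 13, which pulls the condensation forward; because no amide base is free at this stage, enolisation and self-condensation of 4 are held back. The second charge of base then enolises 13 at the outer methoxymethylene, and this carbon adds to the neighbouring ester carbonyl in a 6-(enolendo)-exo-trig Dieckmann closure (bond C6–C5) that forms ring A; loss of methoxide and two enolisations give the aromatic bis-phenoxide with no oxidation step. An E1cB loss of methoxide from the ester to a ketene, followed by 6π closure of the trienolate, would end in the same ring. The closest known reaction types are the base-mediated cyclisation of 2-acetonylbenzoates to naphthalene-1,3-diols and the acylation of 2-methyl-4-pyranone anions by esters; the two have not been run in one flask on a pyranone this crowded, and that is where the risk of the route lies. No stereocentre is created, since the methine centres of 13 and of the closing ring are erased by enolisation. The step needs carbon and not oxygen closure: the enol lactone from attack of the ketone oxygen on the ester can reopen under methoxide, whereas the carbocycle drains irreversibly into the phenoxide, and the C4 carbonyl cannot compete because a bond from C6 to it would bridge the pyranone ring. Methyl esters on both partners make any methoxide exchange degenerate.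

Step 7
Reactants: 14 2-[3,5-bis(benzyloxy)-4-methoxyphenyl]-5,7-dihydroxy-3,6,8-trimethoxychromen-4-one
Product: 15 2-[3,5-bis(benzyloxy)-4-methoxyphenyl]-5-hydroxy-3,6,7,8-tetramethoxychromen-4-one
Conditions: Me2SO4 (1.1 equiv), K2CO3, acetone, rt
Reagents that add atoms: dimethyl sulfate, COS(=O)(=O)OC
Why: Chemoselective phenol O-methylation. The 7-OH is a vinylogous acid para to the C4 carbonyl and is ionised by K2CO3, while the 5-OH is locked in a hydrogen-bonded chelate with that carbonyl and should stay unreactive towards one equivalent of reagent.

Step 8
Reactants: 15 2-[3,5-bis(benzyloxy)-4-methoxyphenyl]-5-hydroxy-3,6,7,8-tetramethoxychromen-4-one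
Product: 16 5,3',5'-trihydroxy-3,6,7,8,4'-pentamethoxyflavone
Conditions: H2 (1 atm), Pd/C (10 wt% palladium on carbon), EtOAc–MeOH, rt
Reagents that add atoms: none
Why: Hydrogenolysis of the two aryl benzyl ethers. The tetrasubstituted C2=C3 bond of the 3-methoxyflavone and the aryl methyl ethers are not reduced under these conditions, and the freed ring B diol meets neither base nor oxidant.

## Compound list

1 | 3,5-dihydroxy-4-methoxybenzoic acid | COc1c(O)cc(C(=O)O)cc1O | starting material
2 | benzyl 3,5-bis(benzyloxy)-4-methoxybenzoate | COc1c(OCc2ccccc2)cc(C(=O)OCc2ccccc2)cc1OCc1ccccc1 | intermediate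
3 | 3,5-bis(benzyloxy)-4-methoxybenzoic acid | COc1c(OCc2ccccc2)cc(C(=O)O)cc1OCc1ccccc1 | intermediate
4 | methyl methoxyacetate | COCC(=O)OC | starting material
5 | 3,5-bis(benzyloxy)-4-methoxybenzoyl chloride | COc1c(OCc2ccccc2)cc(C(=O)Cl)cc1OCc1ccccc1 | intermediate
6 | methyl 3-[3,5-bis(benzyloxy)-4-methoxyphenyl]-2-methoxy-3-oxopropanoate (racemic) | COC(=O)C(OC)C(=O)c1cc(OCc2ccccc2)c(OC)c(OCc2ccccc2)c1 | intermediate
7 | methyl 3-[3,5-bis(benzyloxy)-4-methoxyphenyl]-2,3-dimethoxyprop-2-enoate (E/Z mixture) | COC(=O)C(OC)=C(OC)c1cc(OCc2ccccc2)c(OC)c(OCc2ccccc2)c1 | intermediate
8 | 3-[3,5-bis(benzyloxy)-4-methoxyphenyl]-2,3-dimethoxyprop-2-enoic acid (E/Z mixture) | OC(=O)C(OC)=C(OC)c1cc(OCc2ccccc2)c(OC)c(OCc2ccccc2)c1 | intermediate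
9 | methyl 4-methoxy-3-oxobutanoate (methyl 4-methoxyacetoacetate) | COCC(=O)CC(=O)OC | starting material
10 | 3-[3,5-bis(benzyloxy)-4-methoxyphenyl]-2,3-dimethoxyprop-2-enoyl chloride (E/Z mixture) | ClC(=O)C(OC)=C(OC)c1cc(OCc2ccccc2)c(OC)c(OCc2ccccc2)c1 | intermediate
11 | methyl 5-[3,5-bis(benzyloxy)-4-methoxyphenyl]-4,5-dimethoxy-2-(methoxyacetyl)-3-oxopent-4-enoate (enolised tricarbonyl, E/Z mixture) | COCC(=O)C(C(=O)OC)C(=O)C(OC)=C(OC)c1cc(OCc2ccccc2)c(OC)c(OCc2ccccc2)c1 | intermediate
12 | methyl 6-[3,5-bis(benzyloxy)-4-methoxyphenyl]-5-methoxy-2-(methoxymethyl)-4-oxo-4H-pyran-3-carboxylate | COCc1oc(-c2cc(OCc3ccccc3)c(OC)c(OCc3ccccc3)c2)c(OC)c(=O)c1C(=O)OC | intermediate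
13 | methyl 6-[3,5-bis(benzyloxy)-4-methoxyphenyl]-2-(1,3-dimethoxy-2-oxopropyl)-5-methoxy-4-oxo-4H-pyran-3-carboxylate (racemic, present as its enolate) | COCC(=O)C(OC)c1oc(-c2cc(OCc3ccccc3)c(OC)c(OCc3ccccc3)c2)c(OC)c(=O)c1C(=O)OC | intermediate
14 | 2-[3,5-bis(benzyloxy)-4-methoxyphenyl]-5,7-dihydroxy-3,6,8-trimethoxychromen-4-one | COc1c(OCc2ccccc2)cc(-c2oc3c(OC)c(O)c(OC)c(O)c3c(=O)c2OC)cc1OCc1ccccc1 | intermediate
15 | 2-[3,5-bis(benzyloxy)-4-methoxyphenyl]-5-hydroxy-3,6,7,8-tetramethoxychromen-4-one | COc1c(OCc2ccccc2)cc(-c2oc3c(OC)c(OC)c(OC)c(O)c3c(=O)c2OC)cc1OCc1ccccc1 | intermediate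
16 | 5,3',5'-trihydroxy-3,6,7,8,4'-pentamethoxyflavone, 2-(3,5-dihydroxy-4-methoxyphenyl)-5-hydroxy-3,6,7,8-tetramethoxychromen-4-one | COc1c(O)cc(-c2oc3c(OC)c(OC)c(OC)c(O)c3c(=O)c2OC)cc1O | target

## Step count and risks

Total step count: 8. Longest linear sequence: 8 steps (1 to 16); esters 4 and 9 are bought and enter directly.

Step 6 (key step).
- What may go wrong: the stabilised dienolate of 12 may be too weak a nucleophile, so that proton transfer to 4 and self-condensation of 4 outrun the acylation.
- The sequence may also stall at the stage of 13: the C8 carbanion is cross-conjugated with the ester and lowers its electrophilicity, and closure through the ketone oxygen to an enol lactone can compete.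
- Whenever neutral pyranone is present, conjugate attack of methoxide on the ring is possible.
- Fallback: the two bond formations are taken apart, setting out from 12. Its lithium dienolate (one equivalent of LiN(SiMe3)2, THF, −78 °C) is acylated with N-methoxy-N-methyl-2-methoxyacetamide. This Weinreb amide forms a chelated tetrahedral adduct that neither self-condenses nor releases the ketone before work-up, and ketone 13 is isolated. Ring A is then closed separately with NaOMe in MeOH at reflux, the equilibrating conditions known for the cyclisation of 2-acetonylbenzoates to naphthalene-1,3-diols, under which an enol lactone reopens. The sequence comes back to the route at 14 and makes no compound outside the list (F0).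

Step 3.
- What may go wrong: methylation at carbon instead of oxygen, giving a quaternary α-methyl keto ester, or retro-Claisen cleavage of the enolate on warming.
- Fallback: setting out from 6, ketalisation with HC(OMe)3 and catalytic H2SO4 in MeOH should give methyl 3-[3,5-bis(benzyloxy)-4-methoxyphenyl]-2,3,3-trimethoxypropanoate F1. Acid-catalysed loss of methanol (cat. TsOH, toluene, 100 °C, MeOH distilled off) then leads to 7, where the route is rejoined. No enolate is involved, so carbon alkylation cannot occur.

Step 5.
- What may go wrong: breakdown of the acid-sensitive enol-ether acid chloride by the HCl formed during its preparation, acylation of the keto ester at oxygen instead of carbon, or ring closure through the ester oxygen.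
- Fallback: setting out from 8, activation with 1,1'-carbonyldiimidazole in THF gives, without any acid being formed, the acyl imidazole 3-[3,5-bis(benzyloxy)-4-methoxyphenyl]-1-(imidazol-1-yl)-2,3-dimethoxyprop-2-en-1-one F2. It acylates the magnesium enolate of 9 (MgCl2, Et3N, MeCN; Masamune–Brooks-type C-acylation) to 11, which is cyclised as before, rejoining the route at 12.

Step 7.
- What may go wrong: loss of chemoselectivity. The 7-OH lies between two methoxy groups, and if it reacts slowly, forcing conditions would begin to methylate the chelated 5-OH as well.
- Fallback: setting out from 14, exhaustive methylation (excess Me2SO4, K2CO3, acetone, reflux) gives 2-[3,5-bis(benzyloxy)-4-methoxyphenyl]-3,5,6,7,8-pentamethoxychromen-4-one F3. BCl3 with pentamethylbenzene in CH2Cl2 at −78 to 0 °C then removes in one operation the peri 5-methyl group (boron chelated between O5 and the C4 carbonyl) and both benzyl groups. The route is rejoined at 16, without passing 15.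

## Further compounds

F0 | step 6 | none | none
F1 | step 3 | methyl 3-[3,5-bis(benzyloxy)-4-methoxyphenyl]-2,3,3-trimethoxypropanoate (racemic) | COC(=O)C(OC)C(OC)(OC)c1cc(OCc2ccccc2)c(OC)c(OCc2ccccc2)c1
F2 | step 5 | 3-[3,5-bis(benzyloxy)-4-methoxyphenyl]-1-(imidazol-1-yl)-2,3-dimethoxyprop-2-en-1-one (E/Z mixture) | O=C(n1ccnc1)C(OC)=C(OC)c1cc(OCc2ccccc2)c(OC)c(OCc2ccccc2)c1
F3 | step 7 | 2-[3,5-bis(benzyloxy)-4-methoxyphenyl]-3,5,6,7,8-pentamethoxychromen-4-one | COc1c(OCc2ccccc2)cc(-c2oc3c(OC)c(OC)c(OC)c(OC)c3c(=O)c2OC)cc1OCc1ccccc1
A1 | alternative 1 | 5-(benzyloxy)-2-[3,5-bis(benzyloxy)-4-methoxyphenyl]-6,7,8-trimethoxychromane-3,4-diol (racemic, 2,3-trans-3,4-cis, one enantiomer drawn) | O[C@H]1[C@@H](O)[C@H](c2cc(OCc3ccccc3)c(OC)c(OCc3ccccc3)c2)Oc2c(OC)c(OC)c(OC)c(OCc3ccccc3)c21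
A2 | alternative 1 | 2-{1-[3,5-bis(benzyloxy)-4-methoxyphenyl]-2-oxoethoxy}-6-(benzyloxy)-3,4,5-trimethoxybenzaldehyde (racemic) | O=CC(Oc1c(OC)c(OC)c(OC)c(OCc2ccccc2)c1C=O)c1cc(OCc2ccccc2)c(OC)c(OCc2ccccc2)c1
A3 | alternative 2 | 2-[3,5-bis(benzyloxy)-4-methoxyphenyl]-5-hydroxy-6,7,8-trimethoxychromen-4-one | COc1c(OCc2ccccc2)cc(-c2cc(=O)c3c(O)c(OC)c(OC)c(OC)c3o2)cc1OCc1ccccc1
A4 | alternative 2 | 2-iodo-4,5,6-trimethoxybenzene-1,3-diol | Oc1c(I)c(O)c(OC)c(OC)c1OC
A5 | alternative 2 | 1,3-bis(benzyloxy)-5-ethynyl-2-methoxybenzene | C#Cc1cc(OCc2ccccc2)c(OC)c(OCc2ccccc2)c1
A6 | alternative 3 | 2-[3,5-bis(benzyloxy)-4-methoxyphenyl]-3,5,6,7,8-pentamethoxychromen-4-one | COc1c(OCc2ccccc2)cc(-c2oc3c(OC)c(OC)c(OC)c(OC)c3c(=O)c2OC)cc1OCc1ccccc1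
A7 | alternative 3 | 2,3,4,5-tetramethoxy-6-(trimethylsilyl)phenyl trifluoromethanesulfonate | COc1c(OC)c(OC)c([Si](C)(C)C)c(OS(=O)(=O)C(F)(F)F)c1OC
A8 | alternative 3 | 3,4,5,6-tetramethoxybenzyne | COC1=C(OC)C(OC)=C(OC)C#C1
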